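**Retrosynthetic overview**
1. 20 ⇒ 19 ⇒ 17 ⇒ 15. The C4 MOM ether is removed last. C1–OH comes from a 1,3-syn reduction of a C1 ketone directed by C3–OH. The β-hydroxy ketone comes from N–O cleavage of a 4,5-dihydroisoxazole.
2. 15 ⇒ nitrile oxide 14 (from bisoxazole aldoxime 13) + terminal alkene 7. One [3+2] cycloaddition makes C1–C2 and O–C3 and joins all carbons of the target.
3. Enabling feature: the segment oxazole C4–C1(O)–C2H2–C3(O)–C4(O), a 1,3-dioxygenated pair across an unsubstituted CH2 with an oxygen-bearing stereocentre next to C3. O–C3–C2–C1 maps onto O1–C5–C4–C3 of a dihydroisoxazole, and the C4 alkoxy group steers the dipole (inside-alkoxy effect).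
4. 7 ⇒ allyl MOM ether 2 + acetaldehyde 3 (syn-alkoxyallylboration sets C4 and C5) + palmitoyl chloride 6. 13 ⇒ chloromethyl oxazole 8 + oxazol-5-yl boronate 9 (Suzuki–Miyaura).
5. Rings: both oxazoles are bought intact and linked in step 4. The only ring formed is the temporary dihydroisoxazole (step 7), and it is opened again in step 8.

Key step: step 7

Remark: chain atoms are numbered C1 (carbinol carbon on oxazole C4) to C6 (methyl), and O5 is the acylated oxygen. Compounds 8 and 9 are assumed to be catalogue compounds.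

**Step 1**
Reactants: 1 allyl alcohol
Product: 2 allyl methoxymethyl ether
Conditions: MOMCl, iPr2NEt, CH2Cl2, 0 °C to rt
Reagents that add atoms: chloromethyl methyl ether (MOMCl), COCCl
Why: Williamson-type O-alkylation of the alcohol with the reactive α-chloro ether (MOM protection) installs the alkoxy group that later becomes the C4 oxygen.

**Step 2**
Reactants: 2 allyl methoxymethyl ether; 3 acetaldehyde
Product: 5 (2S,3S)-3-(methoxymethoxy)pent-4-en-2-ol, via Z-alkoxyallylborane 4 (not isolated)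
Conditions: s-BuLi, THF, −78 °C; (+)-Ipc2BOMe, −78 °C; BF3·OEt2, then 3, −78 °C; NaOH, H2O2, 0 °C to rt
Reagents that add atoms: none
Why: In this Brown asymmetric alkoxyallylboration the Z-γ-alkoxyallylborane 4 reacts through a chair Zimmerman–Traxler transition state, so the Z geometry gives the 4,5-syn relation and the isopinocampheyl groups derived from (−)-α-pinene select the aldehyde face that gives (S) at C5 and (S) at C4.

**Step 3**
Reactants: 5 (2S,3S)-3-(methoxymethoxy)pent-4-en-2-ol; 6 palmitoyl chloride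
Product: 7 (2S,3S)-3-(methoxymethoxy)pent-4-en-2-yl hexadecanoate
Conditions: Et3N, DMAP (cat.), CH2Cl2, 0 °C to rt
Reagents that add atoms: none
Why: DMAP-catalysed acylation of the only free hydroxyl fixes the palmitate on O5 before any other hydroxyl exists, with retention at C5.

**Step 4**
Reactants: 8 methyl 2-(chloromethyl)-1,3-oxazole-4-carboxylate; 9 2-(triisopropylsilyl)-1,3-oxazole-5-boronic acid pinacol ester
Product: 11 methyl 2-(1,3-oxazol-5-ylmethyl)-1,3-oxazole-4-carboxylate, via TIPS-protected bisoxazole ester 10 (not isolated)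
Conditions: PdCl2(dppf) (5 mol %), K3PO4, THF/H2O, 60 °C; then 1 M HCl, THF, rt
Reagents that add atoms: none
Why: In this Suzuki–Miyaura coupling of a heterobenzylic chloride zerovalent palladium inserts into the activated C–Cl bond, the C2 silyl group shields the oxazol-5-yl boronate during transmetalation, and dilute acid then removes the labile C2–Si bond by protodesilylation.

**Step 5**
Reactants: 11 methyl 2-(1,3-oxazol-5-ylmethyl)-1,3-oxazole-4-carboxylate
Product: 12 2-(1,3-oxazol-5-ylmethyl)-1,3-oxazole-4-carbaldehyde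
Conditions: i-Bu2AlH (1.2 equiv), CH2Cl2, −78 °C; MeOH, aq. potassium sodium tartrate
Reagents that add atoms: none
Why: Low-temperature i-Bu2AlH partial reduction of an ester to the aldehyde is a standard conversion for electron-poor oxazole-4-carboxylates and touches neither ring nor the bridging CH2.

**Step 6**
Reactants: 12 2-(1,3-oxazol-5-ylmethyl)-1,3-oxazole-4-carbaldehyde
Product: 13 (E)-2-(1,3-oxazol-5-ylmethyl)-1,3-oxazole-4-carbaldehyde oxime
Conditions: NH2OH·HCl, NaOAc, EtOH/H2O, rt
Reagents that add atoms: hydroxylamine hydrochloride, NO.Cl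
Why: Condensation of the aldehyde with hydroxylamine (oxime formation) under acetate buffer is mild enough for the acidic CH2 between the two oxazoles.

**Step 7**
Reactants: 13 (E)-2-(1,3-oxazol-5-ylmethyl)-1,3-oxazole-4-carbaldehyde oxime; 7 (2S,3S)-3-(methoxymethoxy)pent-4-en-2-yl hexadecanoate
Product: 15 (1R,2S)-1-(methoxymethoxy)-1-[(5S)-3-{2-(1,3-oxazol-5-ylmethyl)-1,3-oxazol-4-yl}-4,5-dihydro-1,2-oxazol-5-yl]propan-2-yl hexadecanoate, via nitrile oxide 14 (not isolated)
Conditions: 7 (1.5 equiv), PhI(OAc)2 (slow addition), TFA (cat.), MeOH/CH2Cl2, 0 °C to rt; chromatographic removal of the minor C3 epimer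
Reagents that add atoms: none
Why: PhI(OAc)2 dehydrogenates aldoxime 13 to nitrile oxide 14, which adds to the terminal alkene of 7 in a concerted, asynchronous Huisgen [3+2] cycloaddition in which the dipole carbon bonds to the unsubstituted CH2 terminus (C1–C2) while the dipole oxygen bonds to C3. The closest known reaction type is the nitrile oxide cycloaddition to chiral allyl ethers used as a masked aldol reaction. The 4,5-dihydroisoxazole is closed by intermolecular [3+2] annulation (the C–N–O atoms of the dipole plus the two alkene carbons) and not by cyclisation of a chain. The only new stereocentre, C3, is controlled by the adjacent C4 stereocentre through the inside-alkoxy effect: the OMOM group sits inside, the branched C5 substituent anti and H outside, so the dipole should attack the face that gives the 3,4-anti isomer, (5S) in the ring. Regioselectivity for the 5-substituted ring is secured by the monosubstituted alkene, chemoselectivity over dimerisation of the dipole by its slow generation in the presence of excess 7, and the ester, the acetal and both oxazoles are inert to the dipole. In one operation the step joins all carbons of the target, installs the C3 oxygen with its configuration and leaves C1 at the ketone level (as C=N), so that C3 can later relay its configuration to C1.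

**Step 8**
Reactants: 15 the dihydroisoxazole from step 7
Product: 17 (2S,3S,4S)-4-hydroxy-3-(methoxymethoxy)-6-oxo-6-[2-(1,3-oxazol-5-ylmethyl)-1,3-oxazol-4-yl]hexan-2-yl hexadecanoate, via hydroxy imine 16 (not isolated)
Conditions: H2 (1 atm), Raney Ni, B(OH)3, MeOH/THF/H2O, rt
Reagents that add atoms: water, O
Why: Hydrogenolysis of the weak N–O bond on Raney Ni gives hydroxy imine 16, which the boric acid-buffered water hydrolyses at once to the ketone (reductive isoxazoline opening), and C3 keeps its configuration because only the N–O and C=N bonds react.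

**Step 9**
Reactants: 17 the β-hydroxy ketone from step 8
Product: 19 (2S,3S,4S,6R)-4,6-dihydroxy-3-(methoxymethoxy)-6-[2-(1,3-oxazol-5-ylmethyl)-1,3-oxazol-4-yl]hexan-2-yl hexadecanoate, via diethylborinate chelate 18 (not isolated)
Conditions: Et2BOMe, THF/MeOH (4:1), −78 °C; NaBH4, −78 °C; MeOH co-evaporation
Reagents that add atoms: none
Why: In this Narasaka–Prasad reduction Et2BOMe turns the C3 hydroxyl into borinate 18, whose boron binds the C1 carbonyl oxygen in a six-membered chelate, and external hydride attacks axially to give the 1,3-syn diol and hence (R) at C1, while the palmitate is inert at −78 °C.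

**Step 10**
Reactants: 19 the MOM-protected syn-diol from step 9
Product: 20 (2S,3S,4S,6R)-3,4,6-trihydroxy-6-[2-(1,3-oxazol-5-ylmethyl)-1,3-oxazol-4-yl]hexan-2-yl hexadecanoate (target)
Conditions: ZnBr2 (excess), n-PrSH, CH2Cl2, 0 °C to rt
Reagents that add atoms: none
Why: In this Lewis acid-assisted thiolysis of the acetal ZnBr2 binds the two acetal oxygens and the soft thiol attacks the O–CH2–O carbon, so O4 is released without a cation on its side, under conditions short and mild enough to leave the neighbouring ester in place and every stereocentre untouched.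

**Compound list**
1 | allyl alcohol | C=CCO | starting material
2 | allyl methoxymethyl ether, 3-(methoxymethoxy)prop-1-ene | C=CCOCOC | intermediate
3 | acetaldehyde | CC=O | starting material
4 | [(Z)-3-(methoxymethoxy)allyl]diisopinocampheylborane, Ipc groups from (−)-α-pinene | COCO/C=C\CB([C@H]1C[C@H]2C[C@@H]([C@@H]1C)C2(C)C)[C@H]1C[C@H]2C[C@@H]([C@@H]1C)C2(C)C | intermediate
5 | (2S,3S)-3-(methoxymethoxy)pent-4-en-2-ol | O[C@@H](C)[C@@H](OCOC)C=C | intermediate
6 | palmitoyl chloride (hexadecanoyl chloride) | CCCCCCCCCCCCCCCC(=O)Cl | starting material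
7 | (2S,3S)-3-(methoxymethoxy)pent-4-en-2-yl hexadecanoate | CCCCCCCCCCCCCCCC(=O)O[C@@H](C)[C@@H](OCOC)C=C | intermediate
8 | methyl 2-(chloromethyl)-1,3-oxazole-4-carboxylate | COC(=O)c1coc(CCl)n1 | starting material
9 | 2-(triisopropylsilyl)-1,3-oxazole-5-boronic acid pinacol ester | CC(C)[Si](C(C)C)(C(C)C)c1ncc(o1)B1OC(C)(C)C(C)(C)O1 | starting material
10 | methyl 2-{[2-(triisopropylsilyl)-1,3-oxazol-5-yl]methyl}-1,3-oxazole-4-carboxylate | COC(=O)c1coc(Cc2cnc(o2)[Si](C(C)C)(C(C)C)C(C)C)n1 | intermediate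
11 | methyl 2-(1,3-oxazol-5-ylmethyl)-1,3-oxazole-4-carboxylate | COC(=O)c1coc(Cc2cnco2)n1 | intermediate
12 | 2-(1,3-oxazol-5-ylmethyl)-1,3-oxazole-4-carbaldehyde | O=Cc1coc(Cc2cnco2)n1 | intermediate
13 | (E)-2-(1,3-oxazol-5-ylmethyl)-1,3-oxazole-4-carbaldehyde oxime | O/N=C/c1coc(Cc2cnco2)n1 | intermediate
14 | 2-(1,3-oxazol-5-ylmethyl)-1,3-oxazole-4-carbonitrile oxide | [O-][N+]#Cc1coc(Cc2cnco2)n1 | intermediate
15 | (1R,2S)-1-(methoxymethoxy)-1-[(5S)-3-{2-(1,3-oxazol-5-ylmethyl)-1,3-oxazol-4-yl}-4,5-dihydro-1,2-oxazol-5-yl]propan-2-yl hexadecanoate | CCCCCCCCCCCCCCCC(=O)O[C@@H](C)[C@@H](OCOC)[C@@H]1CC(=NO1)c1coc(Cc2cnco2)n1 | intermediate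
16 | (2S,3S,4S)-4-hydroxy-6-imino-3-(methoxymethoxy)-6-[2-(1,3-oxazol-5-ylmethyl)-1,3-oxazol-4-yl]hexan-2-yl hexadecanoate | CCCCCCCCCCCCCCCC(=O)O[C@@H](C)[C@@H](OCOC)[C@@H](O)CC(=N)c1coc(Cc2cnco2)n1 | intermediate
17 | (2S,3S,4S)-4-hydroxy-3-(methoxymethoxy)-6-oxo-6-[2-(1,3-oxazol-5-ylmethyl)-1,3-oxazol-4-yl]hexan-2-yl hexadecanoate | CCCCCCCCCCCCCCCC(=O)O[C@@H](C)[C@@H](OCOC)[C@@H](O)CC(=O)c1coc(Cc2cnco2)n1 | intermediate
18 | (2S,3S,4S)-4-[(diethylboranyl)oxy]-3-(methoxymethoxy)-6-oxo-6-[2-(1,3-oxazol-5-ylmethyl)-1,3-oxazol-4-yl]hexan-2-yl hexadecanoate | CCCCCCCCCCCCCCCC(=O)O[C@@H](C)[C@@H](OCOC)[C@@H](OB(CC)CC)CC(=O)c1coc(Cc2cnco2)n1 | intermediate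
19 | (2S,3S,4S,6R)-4,6-dihydroxy-3-(methoxymethoxy)-6-[2-(1,3-oxazol-5-ylmethyl)-1,3-oxazol-4-yl]hexan-2-yl hexadecanoate | CCCCCCCCCCCCCCCC(=O)O[C@@H](C)[C@@H](OCOC)[C@@H](O)C[C@@H](O)c1coc(Cc2cnco2)n1 | intermediate
20 | (2S,3S,4S,6R)-3,4,6-trihydroxy-6-[2-(1,3-oxazol-5-ylmethyl)-1,3-oxazol-4-yl]hexan-2-yl hexadecanoate | CCCCCCCCCCCCCCCC(=O)O[C@@H](C)[C@@H](O)[C@@H](O)C[C@@H](O)c1coc(Cc2cnco2)n1 | target

Total step count: 10. Longest linear sequence: 7 steps (steps 4–10, or equally steps 1–3 followed by 7–10).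

**Steps most likely to fail**

**Step 7.** The inside-alkoxy bias of an acyclic allyl ether may give poor facial selectivity at C3. The dipole may dimerise faster than it adds. The oxidant may also attack the doubly activated CH2 between the oxazoles.

The fallback sets out from 7 and 12 and comes back at 19. It makes the same C1–C2 bond by a boron aldol reaction instead of a cycloaddition. Alkene 7 is oxidised by a Wacker-type oxidation suited to protected allylic alcohols (Pd(Quinox)Cl2, AgSbF6, aq. t-BuOOH, CH2Cl2) to the methyl ketone (2S,3R)-3-(methoxymethoxy)-4-oxopentan-2-yl hexadecanoate F1. This ketone is enolised on its methyl side with (−)-Ipc2BCl/Et3N in Et2O and added to aldehyde 12 at −78 °C. The reagent directs attack to the Re face and should give the aldol adduct (2S,3R,6R)-6-hydroxy-3-(methoxymethoxy)-6-[2-(1,3-oxazol-5-ylmethyl)-1,3-oxazol-4-yl]-4-oxohexan-2-yl hexadecanoate F2. Zn(BH4)2 in Et2O then reduces the C3 ketone under chelation by both the C1 hydroxyl (1,3-syn) and the C4 alkoxy group (3,4-anti). The two effects reinforce each other and should give 19.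

**Step 10.** Acetal cleavage next to free hydroxyls may be accompanied by capture of the acetal carbon by the C3 hydroxyl (closure of a cyclic formal). The palmitoyl group may also migrate from O5 to the freed O4.

The fallback sets out from 15 and comes back at 20. It exchanges the acetal for a silyl ether at the one stage where no free hydroxyl is present, so that the last step becomes a buffered fluoride desilylation.
- ZnBr2/n-PrSH on 15 gives the alcohol (1R,2S)-1-hydroxy-1-[(5S)-3-{2-(1,3-oxazol-5-ylmethyl)-1,3-oxazol-4-yl}-4,5-dihydro-1,2-oxazol-5-yl]propan-2-yl hexadecanoate F3.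
- TESOTf/2,6-lutidine gives the silyl ether (1R,2S)-1-(triethylsilyloxy)-1-[(5S)-3-{2-(1,3-oxazol-5-ylmethyl)-1,3-oxazol-4-yl}-4,5-dihydro-1,2-oxazol-5-yl]propan-2-yl hexadecanoate F4.
- Raney Ni/H2/B(OH)3 gives the ketone (2S,3S,4S)-4-hydroxy-6-oxo-6-[2-(1,3-oxazol-5-ylmethyl)-1,3-oxazol-4-yl]-3-(triethylsilyloxy)hexan-2-yl hexadecanoate F5.
- Et2BOMe/NaBH4 gives the syn-diol (2S,3S,4S,6R)-4,6-dihydroxy-6-[2-(1,3-oxazol-5-ylmethyl)-1,3-oxazol-4-yl]-3-(triethylsilyloxy)hexan-2-yl hexadecanoate F6.
- HF·pyridine buffered with pyridine in THF at 0 °C gives 20.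

**Step 4.** Protodeboronation of the heteroaryl boronate, and hydrolysis or N-alkylation at the chloromethyl group, may outrun transmetalation.

The fallback sets out from 8 and comes back at 10. It reverses the polarity of the coupling. Zinc dust/LiCl in THF converts 8 into {[4-(methoxycarbonyl)-1,3-oxazol-2-yl]methyl}zinc chloride F7. Commercial 2-(triisopropylsilyl)oxazole is lithiated at C5 (n-BuLi, THF, −78 °C) and quenched with I2 to give 5-iodo-2-(triisopropylsilyl)-1,3-oxazole F8. A Negishi coupling of the two with Pd(PPh3)4 in THF gives 10, which is desilylated with dilute acid as in the main route.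

**Further compounds**
F1 | step 7 | (2S,3R)-3-(methoxymethoxy)-4-oxopentan-2-yl hexadecanoate | CCCCCCCCCCCCCCCC(=O)O[C@@H](C)[C@@H](OCOC)C(C)=O
F2 | step 7 | (2S,3R,6R)-6-hydroxy-3-(methoxymethoxy)-6-[2-(1,3-oxazol-5-ylmethyl)-1,3-oxazol-4-yl]-4-oxohexan-2-yl hexadecanoate | CCCCCCCCCCCCCCCC(=O)O[C@@H](C)[C@@H](OCOC)C(=O)C[C@@H](O)c1coc(Cc2cnco2)n1
F3 | step 10 | (1R,2S)-1-hydroxy-1-[(5S)-3-{2-(1,3-oxazol-5-ylmethyl)-1,3-oxazol-4-yl}-4,5-dihydro-1,2-oxazol-5-yl]propan-2-yl hexadecanoate | CCCCCCCCCCCCCCCC(=O)O[C@@H](C)[C@@H](O)[C@@H]1CC(=NO1)c1coc(Cc2cnco2)n1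
F4 | step 10 | (1R,2S)-1-(triethylsilyloxy)-1-[(5S)-3-{2-(1,3-oxazol-5-ylmethyl)-1,3-oxazol-4-yl}-4,5-dihydro-1,2-oxazol-5-yl]propan-2-yl hexadecanoate | CCCCCCCCCCCCCCCC(=O)O[C@@H](C)[C@@H](O[Si](CC)(CC)CC)[C@@H]1CC(=NO1)c1coc(Cc2cnco2)n1
F5 | step 10 | (2S,3S,4S)-4-hydroxy-6-oxo-6-[2-(1,3-oxazol-5-ylmethyl)-1,3-oxazol-4-yl]-3-(triethylsilyloxy)hexan-2-yl hexadecanoate | CCCCCCCCCCCCCCCC(=O)O[C@@H](C)[C@@H](O[Si](CC)(CC)CC)[C@@H](O)CC(=O)c1coc(Cc2cnco2)n1
F6 | step 10 | (2S,3S,4S,6R)-4,6-dihydroxy-6-[2-(1,3-oxazol-5-ylmethyl)-1,3-oxazol-4-yl]-3-(triethylsilyloxy)hexan-2-yl hexadecanoate | CCCCCCCCCCCCCCCC(=O)O[C@@H](C)[C@@H](O[Si](CC)(CC)CC)[C@@H](O)C[C@@H](O)c1coc(Cc2cnco2)n1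
F7 | step 4 | {[4-(methoxycarbonyl)-1,3-oxazol-2-yl]methyl}zinc chloride | COC(=O)c1coc(C[Zn]Cl)n1
F8 | step 4 | 5-iodo-2-(triisopropylsilyl)-1,3-oxazole | CC(C)[Si](C(C)C)(C(C)C)c1ncc(I)o1
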